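## Retrosynthetic overview

1. The α-methylene group is unveiled last from a Mannich base (N-methylation, then elimination), so the acetate never meets a strong base.
2. The fourteen-membered ring is closed by an intramolecular B-alkyl Suzuki coupling (C8–C9). Before that, an intermolecular Nozaki–Hiyama–Kishi coupling (C3–C4) joins an ε-lactone aldehyde to a C7 bromo-iodo-diene linchpin that carries both trisubstituted alkenes.
3. The ε-lactone comes from a Baeyer–Villiger ring expansion of a cyclohexanone: the quaternary α-carbon migrates with retention and becomes the tertiary C–O centre (C12).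
4. The cyclohexanone comes from 6-methylcyclohex-2-enone by a new Ir-catalysed acetoxyallylation (C11–C12 bond, both stereocentres and the acetate in one step), then a Rh-catalysed conjugate vinylation (C1).
5. Ring order: six-membered carbocycle (purchased), then seven-membered lactone (ring expansion), then fourteen-membered carbocycle (cross-coupling).

Assumption: racemic 6-methylcyclohex-2-en-1-one is taken as a catalogue chemical; bond labels such as C3–C4 use the bicyclo[10.3.2]heptadecane numbering of the name given for compound 27.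

## Route

Step 1
Reactants: 1 acrolein; 2 acetic anhydride
Product: 3 acrolein diacetate
Conditions: H2SO4 (cat.), neat, 0 °C to rt; distillation
Reagents that add atoms: none
Why: Acid-catalysed acylal formation (addition of the anhydride across the aldehyde C=O) is the standard preparation of allylidene diacetate and creates no stereocentre.

Step 2
Reactants: 4 6-methylcyclohex-2-en-1-one; 3 acrolein diacetate
Product: 6 (1S)-1-[(1R)-1-methyl-2-oxocyclohex-3-en-1-yl]prop-2-en-1-yl acetate, via lithium dienolate 5 (not isolated)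
Conditions: LiN(SiMe3)2, THF, −78 °C; then 3, [Ir(cod)Cl]2 (2 mol %), Feringa-type phosphoramidite (4 mol %; (Ra,Rc,Rc) expected for the 1S acetate), n-PrNH2 pre-activation, THF, −78 to 0 °C
Reagents that add atoms: none
Why: Proposed new method: an Ir-catalysed, branched-selective allylic alkylation of an unstabilised cross-conjugated dienolate with an acyloxy-substituted allyl electrophile, in which ionisation of one acetate of 3 by the cyclometalated Ir–phosphoramidite gives a 1-acetoxy-π-allyl complex whose oxygen-bearing terminus carries most of the positive charge, so the α′-carbon of 5 attacks there from the face opposite to iridium and forges the quaternary-carbon-to-acetoxy-carbon bond with the acetate already in place, the ligand fixing the (S)-acetoxy centre by π-face discrimination and the (R)-quaternary centre through an open transition state that turns the enolate oxygen away from the acetoxy group; the closest known chemistry is the Ir-catalysed allylation of unstabilised ketone and enone enolates with aryl- or alkyl-substituted allyl carbonates (vicinal quaternary and tertiary centres) and the Pd-catalysed asymmetric substitution of allylic gem-diacetates by stabilised nucleophiles.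

Step 3
Reactants: 6 (1S)-1-[(1R)-1-methyl-2-oxocyclohex-3-en-1-yl]prop-2-en-1-yl acetate; 7 potassium ethenyltrifluoroborate
Product: 8 (1S)-1-[(1R,4S)-4-ethenyl-1-methyl-2-oxocyclohexyl]prop-2-en-1-yl acetate
Conditions: [Rh(cod)2]BF4 (3 mol %), (S)-BINAP (3.3 mol %), toluene/H2O, 100 °C
Reagents that add atoms: none
Why: Hayashi–Miyaura Rh-catalysed asymmetric 1,4-addition, in which the vinyl–Rh/(S)-BINAP species adds to the unhindered β-carbon under catalyst control (the (S)-ligand gives the (S)-β-centre as with cyclohex-2-enone itself, the remote quaternary centre exerting little bias) while the isolated vinyl group and the acetate are untouched.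

Step 4
Reactants: 8 (1S)-1-[(1R,4S)-4-ethenyl-1-methyl-2-oxocyclohexyl]prop-2-en-1-yl acetate
Product: 10 (1S)-1-[(1R,4R)-3-[(dimethylamino)methyl]-4-ethenyl-1-methyl-2-oxocyclohexyl]prop-2-en-1-yl acetate as a C-3 epimer mixture, via trimethylsilyl enol ether 9 (not isolated)
Conditions: TMSOTf, Et3N, CH2Cl2, 0 °C; then CH2=NMe2+ I−, rt; aq. NaHCO3
Reagents that add atoms: Eschenmoser's salt (N,N-dimethylmethylideneammonium iodide), C=[N+](C)C.[I-]
Why: Soft enolisation followed by a Mannich reaction, which works because only C-3 carries α-hydrogens, TMSOTf/Et3N silylates the ketone without enolising the acetate, and the new C-3 centre is irrelevant since it becomes sp2 in the last step.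

Step 5
Reactants: 10 (1S)-1-[(1R,4R)-3-[(dimethylamino)methyl]-4-ethenyl-1-methyl-2-oxocyclohexyl]prop-2-en-1-yl acetate
Product: 11 (1S)-1-[(2R,5R)-6-[(dimethylamino)methyl]-5-ethenyl-2-methyl-7-oxooxepan-2-yl]prop-2-en-1-yl acetate as a C-6 epimer mixture
Conditions: m-CPBA (1.5 equiv), CF3CO2H (1.1 equiv), CH2Cl2, 0 °C to rt; aq. NaHCO3/Na2S2O3
Reagents that add atoms: m-chloroperbenzoic acid, OOC(=O)c1cccc(Cl)c1
Why: Baeyer–Villiger ring expansion (Criegee 1,2-shift from carbon to oxygen), in which the quaternary α-carbon migrates with retention in preference to the secondary α-carbon (further retarded by the β-ammonium group) to give the ε-lactone with the tertiary C–O centre of the target, while protonation by CF3CO2H protects the amine from N-oxidation and speeds the ketone oxidation relative to the slow epoxidation of the two mono-substituted alkenes.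

Step 6
Reactants: 11 (1S)-1-[(2R,5R)-6-[(dimethylamino)methyl]-5-ethenyl-2-methyl-7-oxooxepan-2-yl]prop-2-en-1-yl acetate
Product: 13 (1S)-1-[(2R,5R)-6-[(dimethylamino)methyl]-5-(2-hydroxyethyl)-2-methyl-7-oxooxepan-2-yl]prop-2-en-1-yl acetate, via B-alkyl-9-BBN adduct 12 (not isolated)
Conditions: 9-BBN (1.3 equiv), THF, 0 °C; then NaBO3·4H2O, THF/H2O, rt
Reagents that add atoms: sodium perborate tetrahydrate, [Na+].[O-]B1OO1.O.O.O.O
Why: Chemoselective anti-Markovnikov hydroboration–oxidation, in which 9-BBN adds to the unhindered ring vinyl group far faster than to the vinyl group flanked by the acetoxy-bearing carbon and the quaternary centre (steric and inductive retardation), and perborate oxidation spares lactone and acetate.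

Step 7
Reactants: 13 (1S)-1-[(2R,5R)-6-[(dimethylamino)methyl]-5-(2-hydroxyethyl)-2-methyl-7-oxooxepan-2-yl]prop-2-en-1-yl acetate
Product: 14 (1S)-1-[(2R,5R)-6-[(dimethylamino)methyl]-2-methyl-7-oxo-5-(2-oxoethyl)oxepan-2-yl]prop-2-en-1-yl acetate
Conditions: Dess–Martin periodinane, NaHCO3, CH2Cl2, 0 °C
Reagents that add atoms: none
Why: Dess–Martin oxidation of the primary alcohol to the aldehyde under buffered conditions that tolerate the tertiary amine, the lactone and the acetate.

Step 8
Reactants: 15 but-2-yn-1-ol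
Product: 17 (2Z)-3-bromobut-2-en-1-ol, via cyclic alkenylalanate 16 (not isolated)
Conditions: NaAlH2(OCH2CH2OMe)2, Et2O, 0 °C to rt; then N-bromosuccinimide, −78 °C
Reagents that add atoms: N-bromosuccinimide, O=C1CCC(=O)N1Br
Why: Hydroxyl-directed trans-hydroalumination of the propargylic alcohol places aluminium at C-3 cis to the CH2O group in a five-membered alanate, and bromodealumination with retention fixes the (Z)-bromoalkene.

Step 9
Reactants: 17 (2Z)-3-bromobut-2-en-1-ol
Product: 18 (2Z)-1,3-dibromobut-2-ene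
Conditions: PBr3, Et2O, 0 °C
Reagents that add atoms: phosphorus tribromide, BrP(Br)Br
Why: Standard SN2-type conversion of a primary allylic alcohol into the bromide, which leaves the alkene geometry untouched.

Step 10
Reactants: 18 (2Z)-1,3-dibromobut-2-ene; 19 prop-1-yn-1-ylmagnesium bromide
Product: 20 (2Z)-2-bromohept-2-en-5-yne
Conditions: CuBr·SMe2 (5 mol %), THF, −20 to 0 °C
Reagents that add atoms: none
Why: Copper-catalysed SN2 coupling of an alkynyl Grignard reagent with a primary allylic bromide gives the skipped enyne, the vinylic bromide being inert and the (Z)-geometry retained.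

Step 11
Reactants: 20 (2Z)-2-bromohept-2-en-5-yne
Product: 22 (2Z,5E)-2-bromo-6-iodohepta-2,5-diene, via alkenylzirconocene chloride 21 (not isolated)
Conditions: Cp2Zr(H)Cl (1.5 equiv), THF, rt then 50 °C; then I2, 0 °C
Reagents that add atoms: iodine, II
Why: Hydrozirconation–iodination, in which syn addition of Zr–H across the alkyne (zirconium equilibrating to the less hindered methyl-bearing carbon) followed by iodinolysis with retention gives the (E)-2-iodoalkene while the trisubstituted bromoalkene does not react.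

Step 12
Reactants: 14 (1S)-1-[(2R,5R)-6-[(dimethylamino)methyl]-2-methyl-7-oxo-5-(2-oxoethyl)oxepan-2-yl]prop-2-en-1-yl acetate; 22 (2Z,5E)-2-bromo-6-iodohepta-2,5-diene
Product: 23 (1S)-1-[(2R,5R)-5-[(2R,3E,6Z)-7-bromo-2-hydroxy-3-methylocta-3,6-dien-1-yl]-6-[(dimethylamino)methyl]-2-methyl-7-oxooxepan-2-yl]prop-2-en-1-yl acetate
Conditions: CrCl2 (4 equiv), NiCl2 (1 mol %), Kishi oxazoline–sulfonamide ligand (enantiomer giving the 2′R alcohol), Et3N, THF, rt
Reagents that add atoms: none
Why: Nozaki–Hiyama–Kishi coupling, in which zerovalent nickel inserts into the C–I bond much faster than into the C–Br bond, the alkenylchromium adds only to the aldehyde with retention of the (E)-geometry, and the chiral sulfonamide-bound chromium sets the (R)-carbinol centre (C3 of the target) by reagent control.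

Step 13
Reactants: 23 (1S)-1-[(2R,5R)-5-[(2R,3E,6Z)-7-bromo-2-hydroxy-3-methylocta-3,6-dien-1-yl]-6-[(dimethylamino)methyl]-2-methyl-7-oxooxepan-2-yl]prop-2-en-1-yl acetate
Product: 25 (1R,3R,4E,7Z,11S,12R)-15-[(dimethylamino)methyl]-3-hydroxy-4,8,12-trimethyl-14-oxo-13-oxabicyclo[10.3.2]heptadeca-4,7-dien-11-yl acetate as a C-15 epimer mixture, via bis-borylated intermediate 24 (not isolated)
Conditions: 9-BBN (3 equiv), THF, rt to 40 °C; then syringe-pump addition to Pd(dppf)Cl2 (15 mol %), AsPh3, Cs2CO3, DMF/THF/H2O, 50 °C, 2 mM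
Reagents that add atoms: none
Why: Intramolecular B-alkyl Suzuki–Miyaura coupling, in which 9-BBN hydroborates only the remaining terminal vinyl group (the trisubstituted alkenes and the bromoalkene are inert) and Pd-catalysed sp3–sp2 coupling at high dilution closes the fourteen-membered ring with retention of the (Z)-alkene geometry, no stereocentre being created.

Step 14
Reactants: 25 (1R,3R,4E,7Z,11S,12R)-15-[(dimethylamino)methyl]-3-hydroxy-4,8,12-trimethyl-14-oxo-13-oxabicyclo[10.3.2]heptadeca-4,7-dien-11-yl acetate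
Product: 27 (1R,3R,4E,7Z,11S,12R)-3-hydroxy-4,8,12-trimethyl-15-methylidene-14-oxo-13-oxabicyclo[10.3.2]heptadeca-4,7-dien-11-yl acetate (CNP0130972.5), via trimethylammonium iodide 26 (not isolated)
Conditions: MeI, MeOH, rt; then aq. NaHCO3, CH2Cl2, rt
Reagents that add atoms: none
Why: Exhaustive N-methylation followed by base-induced β-elimination of trimethylamine (E1cB, Hofmann type) unveils the α-methylene lactone under conditions that leave the acetate, the allylic alcohol and the skipped diene untouched.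

## Compound list

1 | acrolein (prop-2-enal) | C=CC=O | starting material
2 | acetic anhydride | CC(=O)OC(C)=O | starting material
3 | acrolein diacetate (prop-2-ene-1,1-diyl diacetate) | C=CC(OC(C)=O)OC(C)=O | intermediate
4 | 6-methylcyclohex-2-en-1-one (racemic) | CC1CCC=CC1=O | starting material
5 | lithium 2-methylcyclohexa-1,5-dien-1-olate (cross-conjugated dienolate of 4) | CC1=C(O[Li])C=CCC1 | intermediate
6 | (1S)-1-[(1R)-1-methyl-2-oxocyclohex-3-en-1-yl]prop-2-en-1-yl acetate | O=C1C=CCC[C@]1(C)[C@@H](OC(C)=O)C=C | intermediate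
7 | potassium ethenyltrifluoroborate | [K+].C=C[B-](F)(F)F | starting material
8 | (1S)-1-[(1R,4S)-4-ethenyl-1-methyl-2-oxocyclohexyl]prop-2-en-1-yl acetate | O=C1C[C@@H](C=C)CC[C@]1(C)[C@@H](OC(C)=O)C=C | intermediate
9 | (1S)-1-[(1R,4R)-4-ethenyl-1-methyl-2-[(trimethylsilyl)oxy]cyclohex-2-en-1-yl]prop-2-en-1-yl acetate | C[Si](C)(C)OC1=C[C@@H](C=C)CC[C@]1(C)[C@@H](OC(C)=O)C=C | intermediate
10 | (1S)-1-[(1R,4R)-3-[(dimethylamino)methyl]-4-ethenyl-1-methyl-2-oxocyclohexyl]prop-2-en-1-yl acetate (C-3 epimer mixture) | O=C1C(CN(C)C)[C@@H](C=C)CC[C@]1(C)[C@@H](OC(C)=O)C=C | intermediate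
11 | (1S)-1-[(2R,5R)-6-[(dimethylamino)methyl]-5-ethenyl-2-methyl-7-oxooxepan-2-yl]prop-2-en-1-yl acetate (C-6 epimer mixture) | O=C1O[C@@](C)([C@@H](OC(C)=O)C=C)CC[C@H](C=C)C1CN(C)C | intermediate
12 | B-alkyl-9-BBN adduct of 11 (9-borabicyclo[3.3.1]nonan-9-yl on the terminal carbon of the former C-5 vinyl group) | O=C1O[C@@](C)([C@@H](OC(C)=O)C=C)CC[C@H](CCB2C3CCCC2CCC3)C1CN(C)C | intermediate
13 | (1S)-1-[(2R,5R)-6-[(dimethylamino)methyl]-5-(2-hydroxyethyl)-2-methyl-7-oxooxepan-2-yl]prop-2-en-1-yl acetate | O=C1O[C@@](C)([C@@H](OC(C)=O)C=C)CC[C@H](CCO)C1CN(C)C | intermediate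
14 | (1S)-1-[(2R,5R)-6-[(dimethylamino)methyl]-2-methyl-7-oxo-5-(2-oxoethyl)oxepan-2-yl]prop-2-en-1-yl acetate | O=C1O[C@@](C)([C@@H](OC(C)=O)C=C)CC[C@H](CC=O)C1CN(C)C | intermediate
15 | but-2-yn-1-ol | CC#CCO | starting material
16 | sodium cyclic (Z)-alkenylalanate (Al bonded to O-1 and C-3 of the but-2-en-1-olate and to two 2-methoxyethoxy groups) | [Na+].CC1=CCO[Al-]1(OCCOC)OCCOC | intermediate
17 | (2Z)-3-bromobut-2-en-1-ol | OC/C=C(/C)Br | intermediate
18 | (2Z)-1,3-dibromobut-2-ene | BrC/C=C(/C)Br | intermediate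
19 | prop-1-yn-1-ylmagnesium bromide | CC#C[Mg]Br | starting material
20 | (2Z)-2-bromohept-2-en-5-yne | CC#CC/C=C(/C)Br | intermediate
21 | [(2E,5Z)-6-bromohepta-2,5-dien-2-yl]chlorobis(cyclopentadienyl)zirconium | Cl[Zr](C1C=CC=C1)(C1C=CC=C1)/C(C)=C/C/C=C(/C)Br | intermediate
22 | (2Z,5E)-2-bromo-6-iodohepta-2,5-diene | I/C(C)=C/C/C=C(/C)Br | intermediate
23 | (1S)-1-[(2R,5R)-5-[(2R,3E,6Z)-7-bromo-2-hydroxy-3-methylocta-3,6-dien-1-yl]-6-[(dimethylamino)methyl]-2-methyl-7-oxooxepan-2-yl]prop-2-en-1-yl acetate | O=C1O[C@@](C)([C@@H](OC(C)=O)C=C)CC[C@H](C[C@@H](O)/C(C)=C/C/C=C(/C)Br)C1CN(C)C | intermediate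
24 | O,B-bis(9-borabicyclo[3.3.1]nonan-9-yl) derivative of 23 (borinate on the carbinol oxygen; alkylborane on the terminal carbon of the former vinyl group) | O=C1O[C@@](C)([C@@H](OC(C)=O)CCB2C3CCCC2CCC3)CC[C@H](C[C@@H](OB2C3CCCC2CCC3)/C(C)=C/C/C=C(/C)Br)C1CN(C)C | intermediate
25 | (1R,3R,4E,7Z,11S,12R)-15-[(dimethylamino)methyl]-3-hydroxy-4,8,12-trimethyl-14-oxo-13-oxabicyclo[10.3.2]heptadeca-4,7-dien-11-yl acetate (C-15 epimer mixture) | CN(C)CC1C(=O)O[C@]2(C)CC[C@@H]1C[C@@H](O)/C(C)=C/C/C=C(/C)CC[C@@H]2OC(C)=O | intermediate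
26 | N-methyl quaternary ammonium iodide of 25 (trimethylammoniomethyl group at C-15) | [I-].C[N+](C)(C)CC1C(=O)O[C@]2(C)CC[C@@H]1C[C@@H](O)/C(C)=C/C/C=C(/C)CC[C@@H]2OC(C)=O | intermediate
27 | (1R,3R,4E,7Z,11S,12R)-3-hydroxy-4,8,12-trimethyl-15-methylidene-14-oxo-13-oxabicyclo[10.3.2]heptadeca-4,7-dien-11-yl acetate (CNP0130972.5) | C=C1C(=O)O[C@]2(C)CC[C@@H]1C[C@@H](O)/C(C)=C/C/C=C(/C)CC[C@@H]2OC(C)=O | target

## Step count and risks

Total step count: 14. Longest linear sequence: 10 steps (1, 2, 3, 4, 5, 6, 7, 12, 13, 14); the linchpin branch (8–11) is 4 steps.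

**Step 2 (the proposed new reaction).** The risks are acyl transfer from the gem-diacetate to the enolate, linear instead of branched attack, and incomplete control of the quaternary centre relative to the acetoxy centre. The ligand antipode is swapped if the sense of induction at the acetoxy carbon turns out opposite. Fallback with known chemistry, setting out from 4 and 1 and returning at 6: 4 is deprotonated at C-6 with LiN(iPr)2 (THF, −78 °C) and the dienolate is added to acrolein 1 in an ordinary lithium aldol reaction (1,2-addition). The racemic diastereomer with the relative configuration of 6 is separated on silica and resolved by preparative chromatography on a chiral stationary phase to give (6R)-6-[(1S)-1-hydroxyprop-2-en-1-yl]-6-methylcyclohex-2-en-1-one F1. F1 is acetylated (acetic anhydride 2, DMAP, pyridine, 0 °C) to 6.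

**Step 12.** The risks are the level of ligand control at the new carbinol with a β-branched aldehyde and some competing insertion into the C–Br bond. Fallback, setting out from 14 and 22 and returning at 23: the coupling is run without a chiral ligand (CrCl2, 1 mol % NiCl2, DMSO/THF) to give the carbinol as a mixture of epimers, (1S)-1-[(2R,5R)-5-[(2RS,3E,6Z)-7-bromo-2-hydroxy-3-methylocta-3,6-dien-1-yl]-6-[(dimethylamino)methyl]-2-methyl-7-oxooxepan-2-yl]prop-2-en-1-yl acetate F2. Dess–Martin oxidation gives the enone (1S)-1-[(2R,5R)-5-[(3E,6Z)-7-bromo-3-methyl-2-oxoocta-3,6-dien-1-yl]-6-[(dimethylamino)methyl]-2-methyl-7-oxooxepan-2-yl]prop-2-en-1-yl acetate F3. Corey–Bakshi–Shibata reduction ((S)-2-methyl-oxazaborolidine, catecholborane, toluene, −78 °C) then sets the (R)-alcohol under reagent control and returns 23.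

**Step 13.** The risks are oligomerisation instead of ring closure, slow hydroboration of the hindered vinyl group and protodeboronation. Fallback, setting out from 13 and 20 and returning at 25: the order of the two carbon–carbon couplings is reversed, so that the ring is closed at C3–C4 instead of C8–C9. 13 is hydroborated at its remaining vinyl group (9-BBN, THF) to the O,B-bis(9-borabicyclo[3.3.1]nonan-9-yl) adduct of 13 F4. F4 is cross-coupled intermolecularly with the bromoalkene 20 (Pd(dppf)Cl2, AsPh3, Cs2CO3, DMF/H2O) to give (1S,4Z)-1-[(2R,5R)-6-[(dimethylamino)methyl]-5-(2-hydroxyethyl)-2-methyl-7-oxooxepan-2-yl]-4-methylnon-4-en-7-yn-1-yl acetate F5. Dess–Martin oxidation gives the ynal (1S,4Z)-1-[(2R,5R)-6-[(dimethylamino)methyl]-2-methyl-7-oxo-5-(2-oxoethyl)oxepan-2-yl]-4-methylnon-4-en-7-yn-1-yl acetate F6. Nickel-catalysed reductive alkyne–aldehyde macrocyclisation (Ni(cod)2, the bulky N-heterocyclic carbene IPr, Et3SiH, toluene, 5 mM; endocyclic mode, syn addition giving the E-alkene, with C-3 then relying on macrocyclic control) delivers (1R,3R,4E,7Z,11S,12R)-15-[(dimethylamino)methyl]-4,8,12-trimethyl-14-oxo-3-[(triethylsilyl)oxy]-13-oxabicyclo[10.3.2]heptadeca-4,7-dien-11-yl acetate F7. HF·pyridine (THF, 0 °C) removes the silyl group to give 25.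

Further compounds
F1 | step 2 | (6R)-6-[(1S)-1-hydroxyprop-2-en-1-yl]-6-methylcyclohex-2-en-1-one | O=C1C=CCC[C@]1(C)[C@@H](O)C=C
F2 | step 12 | (1S)-1-[(2R,5R)-5-[(2RS,3E,6Z)-7-bromo-2-hydroxy-3-methylocta-3,6-dien-1-yl]-6-[(dimethylamino)methyl]-2-methyl-7-oxooxepan-2-yl]prop-2-en-1-yl acetate (carbinol epimer mixture) | O=C1O[C@@](C)([C@@H](OC(C)=O)C=C)CC[C@H](CC(O)/C(C)=C/C/C=C(/C)Br)C1CN(C)C
F3 | step 12 | (1S)-1-[(2R,5R)-5-[(3E,6Z)-7-bromo-3-methyl-2-oxoocta-3,6-dien-1-yl]-6-[(dimethylamino)methyl]-2-methyl-7-oxooxepan-2-yl]prop-2-en-1-yl acetate | O=C1O[C@@](C)([C@@H](OC(C)=O)C=C)CC[C@H](CC(=O)/C(C)=C/C/C=C(/C)Br)C1CN(C)C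
F4 | step 13 | O,B-bis(9-borabicyclo[3.3.1]nonan-9-yl) adduct of 13 (borinate on the primary oxygen; alkylborane on the terminal carbon of the former vinyl group) | O=C1O[C@@](C)([C@@H](OC(C)=O)CCB2C3CCCC2CCC3)CC[C@H](CCOB2C3CCCC2CCC3)C1CN(C)C
F5 | step 13 | (1S,4Z)-1-[(2R,5R)-6-[(dimethylamino)methyl]-5-(2-hydroxyethyl)-2-methyl-7-oxooxepan-2-yl]-4-methylnon-4-en-7-yn-1-yl acetate | O=C1O[C@@](C)([C@@H](OC(C)=O)CC/C(C)=C\CC#CC)CC[C@H](CCO)C1CN(C)C
F6 | step 13 | (1S,4Z)-1-[(2R,5R)-6-[(dimethylamino)methyl]-2-methyl-7-oxo-5-(2-oxoethyl)oxepan-2-yl]-4-methylnon-4-en-7-yn-1-yl acetate | O=C1O[C@@](C)([C@@H](OC(C)=O)CC/C(C)=C\CC#CC)CC[C@H](CC=O)C1CN(C)C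
F7 | step 13 | (1R,3R,4E,7Z,11S,12R)-15-[(dimethylamino)methyl]-4,8,12-trimethyl-14-oxo-3-[(triethylsilyl)oxy]-13-oxabicyclo[10.3.2]heptadeca-4,7-dien-11-yl acetate | CN(C)CC1C(=O)O[C@]2(C)CC[C@@H]1C[C@@H](O[Si](CC)(CC)CC)/C(C)=C/C/C=C(/C)CC[C@@H]2OC(C)=O
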